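**Overview**

- Drimane numbering is used: ring A = C1–C5 and C10, ring B = C5–C10, C11 on C9, C12 on C8. The route rests on one feature: the methyl-bearing quaternary C10 is allylic, through C5, to the oxygenated C6, so a C6–O stereocentre on a C6–C5=C10 unit can be consumed to set C10 while C9 (carrying C11) is bonded to C10.
- Target ⇒ di-tert-butyl ester 6β-ol (acylation, acidolysis) ⇒ C6 ketone ⇒ α-face hydrogenation of a C8=C9 diester (cis 8β,9β) ⇒ C5=C6 hydroboration ⇒ carbonylation of a C8 enol triflate (C12) ⇒ tert-butyl 8-oxodrim-5-en-11-oate.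
- Key disconnection C9–C10 by a [3,3] shift (Ireland–Claisen) of the silyl ketene acetal of a (6S)-6-(2,6,6-trimethylcyclohexenyl)-δ-lactone. Ring A is bought with β-cyclocitral, ring B is closed in the key step, and no other ring is formed.
- C8 goes through the rearrangement as a 4,6-trans silyloxy carbinol and is oxidised to the ketone two steps later. A 2,4-dione would have to be enolised towards C7, giving a 2H-pyran-type dienolate in which C6–O cleavage (ring opening to a dienoate) competes, and its β-keto acid product could decarboxylate.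
- The lactone is made from β-cyclocitral by asymmetric allylboration (sets C6), acryloylation, ring-closing metathesis and conjugate borylation–oxidation.

Key step: step 5

Remark: 1, 2 (the reagent derived from (+)-α-pinene), 5 and 23 are taken as purchasable; α/β refer to the usual drimane orientation (C10 methyl β).

**Step 1**
Reactants: 1 β-cyclocitral; 2 (−)-B-allyldiisopinocampheylborane
Product: 4 (S)-1-(2,6,6-trimethylcyclohex-1-en-1-yl)but-3-en-1-ol, via borinate ester 3 (not isolated)
Conditions: 2 (1.3 equiv), Et2O, −78 °C; then 3 M NaOH, 30% H2O2, 0 → 23 °C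
Reagents that add atoms: (−)-B-allyldiisopinocampheylborane (2), C=CCB([C@@H]1C[C@@H]2C[C@H]([C@H]1C)C2(C)C)[C@@H]1C[C@@H]2C[C@H]([C@H]1C)C2(C)C (boron retained only in intermediate 3)
Why: Brown asymmetric allylboration through a chair-like six-membered transition state, in which the isopinocampheyl groups from (+)-α-pinene should direct the allyl group to the Si face of the aldehyde and so set the (S)-carbinol C6, the reagent being reactive enough for this hindered enal.

**Step 2**
Reactants: 4 (S)-homoallylic alcohol; 5 acryloyl chloride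
Product: 6 (S)-1-(2,6,6-trimethylcyclohex-1-en-1-yl)but-3-en-1-yl prop-2-enoate
Conditions: 5 (1.5 equiv), Et3N, DMAP (10 mol%), CH2Cl2, 0 °C
Reagents that add atoms: acryloyl chloride (5), C=CC(=O)Cl
Why: O-acylation of the secondary allylic alcohol by the acid chloride under nucleophilic catalysis, which does not touch the C6 stereocentre.

**Step 3**
Reactants: 6 acrylate ester
Product: 7 (S)-6-(2,6,6-trimethylcyclohex-1-en-1-yl)-5,6-dihydro-2H-pyran-2-one
Conditions: second-generation Grubbs catalyst RuCl2(=CHPh)(PCy3)(H2IMes) (3 mol%), CH2Cl2, 40 °C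
Reagents that add atoms: none
Why: Ring-closing metathesis of the acrylate with the terminal alkene gives the 5,6-dihydropyran-2-one, the tetrasubstituted cyclohexene being inert to the ruthenium carbene and loss of ethene driving the closure.

**Step 4**
Reactants: 7 unsaturated lactone
Product: 9 (4R,6S)-4-hydroxy-6-(2,6,6-trimethylcyclohex-1-en-1-yl)oxan-2-one, via β-boryl lactone 8 (not isolated)
Conditions: CuCl (5 mol%), Xantphos (5 mol%), NaOtBu (10 mol%), B2pin2 (1.1 equiv), MeOH (2 equiv), THF, 23 °C; then 30% H2O2, aq. NaHCO3, 0 °C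
Reagents that add atoms: bis(pinacolato)diboron, CC1(C)OB(OC1(C)C)B1OC(C)(C)C(C)(C)O1 (boron retained only in intermediate 8); hydrogen peroxide, OO
Why: Copper-catalysed conjugate borylation of the unsaturated lactone followed by stereoretentive C–B oxidation, in which the boryl-copper species should add to C8 on the lactone face opposite the C6 substituent (axial attack on the half-chair) and give the 4,6-trans hydroxy lactone.

**Step 5**
Reactants: 9 trans-hydroxy lactone
Product: 12 (1S,2R,8aR)-2-hydroxy-5,5,8a-trimethyl-1,2,3,5,6,7,8,8a-octahydronaphthalene-1-carboxylic acid, via bis-silyl ketene acetal 10 (not isolated), via rearranged bis-silyl ester 11 (not isolated)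
Conditions: LiN(iPr)2 (2.2 equiv), THF, −78 °C; TBSCl (2.6 equiv), DMPU, −78 → 23 °C; toluene, 110 °C; then aq. HF, MeCN, 0 → 23 °C
Reagents that add atoms: tert-butyldimethylsilyl chloride, CC(C)(C)[Si](C)(C)Cl (silicon retained only in intermediates 10 and 11)
Why: Double deprotonation gives an alkoxide–enolate (a β-alkoxide enolate does not β-eliminate), silylation gives ketene acetal 10 in which C9=C11 is tied through the ring oxygen to allylic C6, and on heating a concerted suprafacial [3,3] shift bonds C9 to C10 while the C6–O bond breaks and the alkene moves to C5=C6. The closest known reaction is the Ireland–Claisen rearrangement of silyl ketene acetals of alkenyl lactones to cycloalkene carboxylic acids, which includes six-membered lactones that must react through a boat. Ring B (C5–C10) is closed in the pericyclic event itself: because C7–C8 bridges C6 and C9, the six reacting atoms are held in a boat inside a bicyclo[2.2.2]octane-like array, so the lactone ring is exchanged for the carbocycle without an open-chain stage. The new quaternary stereocentre C10 is controlled by the (S)-C6–O stereocentre, since C9 is delivered to the face of C10 from which oxygen departs (the α face when C7 lies s-cis to C10, the only geometry the ring allows), which places the C10 methyl β; C9 forms with its carboxyl α but becomes enolisable in step 7 and needs no control. The step needs complete chirality transfer and rearrangement in preference to C6–O ionisation or silyl migration, and this should be secured by the alkene geometry fixed within ring A, the enforced boat, the non-polar medium and the trans C8 silyloxy group, which points away from the C10 methyl. Fluoride work-up then removes both silyl groups and leaves a β-hydroxy acid that cannot decarboxylate.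

**Step 6**
Reactants: 12 hydroxy acid
Product: 13 tert-butyl (1S,2R,8aR)-2-hydroxy-5,5,8a-trimethyl-1,2,3,5,6,7,8,8a-octahydronaphthalene-1-carboxylate
Conditions: tert-butyl 2,2,2-trichloroacetimidate (2 equiv), CH2Cl2–cyclohexane, 23 °C
Reagents that add atoms: tert-butyl 2,2,2-trichloroacetimidate, CC(C)(C)OC(=N)C(Cl)(Cl)Cl
Why: O-alkylation of the carboxylic acid by the imidate (tert-butyl cation transfer promoted by the acid itself) esterifies the hindered carboxyl next to quaternary C10 without an added acid catalyst and leaves the secondary alcohol free.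

**Step 7**
Reactants: 13 hydroxy ester
Product: 14 tert-butyl (1R,8aR)-5,5,8a-trimethyl-2-oxo-1,2,3,5,6,7,8,8a-octahydronaphthalene-1-carboxylate (tert-butyl 8-oxodrim-5-en-11-oate; C9 labile and drawn as the equatorial 9β-ester)
Conditions: Dess–Martin periodinane, NaHCO3, CH2Cl2, 0 → 23 °C
Reagents that add atoms: none
Why: Dess–Martin oxidation of the secondary alcohol under buffered, non-basic conditions keeps the β,γ-alkene in place, and C9, now the enolisable carbon of a β-keto ester, should equilibrate through the enol to the equatorial ester.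

**Step 8**
Reactants: 14 β-keto ester
Product: 15 tert-butyl (8aS)-5,5,8a-trimethyl-2-(trifluoromethylsulfonyloxy)-3,5,6,7,8,8a-hexahydronaphthalene-1-carboxylate
Conditions: NaH (1.1 equiv), Et2O, 0 °C; Tf2O (1.2 equiv), 0 °C
Reagents that add atoms: trifluoromethanesulfonic anhydride, O=S(=O)(OS(=O)(=O)C(F)(F)F)C(F)(F)F
Why: Deprotonation at the doubly activated C9, far more acidic than the C7 hydrogens, and O-sulfonylation of the enolate (enol triflate formation) fix the alkene at C8=C9.

**Step 9**
Reactants: 15 enol triflate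
Product: 16 (8aS)-1-(tert-butoxycarbonyl)-5,5,8a-trimethyl-3,5,6,7,8,8a-hexahydronaphthalene-2-carboxylic acid
Conditions: Pd(OAc)2 (5 mol%), dppp (6 mol%), CO (1 atm), Et3N, DMF–H2O (5:1), 70 °C
Reagents that add atoms: carbon monoxide, [C-]#[O+]; water, O
Why: Palladium-catalysed hydroxycarbonylation of the enol triflate (oxidative addition to zerovalent palladium formed in the flask, CO insertion, capture of the acylpalladium by water) installs C12 on C8 without moving the alkene.

**Step 10**
Reactants: 16 acid
Product: 17 di-tert-butyl (8aS)-5,5,8a-trimethyl-3,5,6,7,8,8a-hexahydronaphthalene-1,2-dicarboxylate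
Conditions: tert-butyl 2,2,2-trichloroacetimidate (2 equiv), CH2Cl2–cyclohexane, 23 °C
Reagents that add atoms: tert-butyl 2,2,2-trichloroacetimidate, CC(C)(C)OC(=N)C(Cl)(Cl)Cl
Why: The same imidate O-alkylation as in step 6 gives two tert-butyl esters, which can be removed by acid in the presence of the trienoate and whose bulk retards lactonisation onto a 6β-hydroxyl.

**Step 11**
Reactants: 17 diene diester
Product: 19 di-tert-butyl (4S,4aS,8aS)-4-hydroxy-5,5,8a-trimethyl-3,4,4a,5,6,7,8,8a-octahydronaphthalene-1,2-dicarboxylate (6α-OH and 5α-H), via C6 alkylborane 18 (not isolated)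
Conditions: BH3·THF (3 equiv), THF, 0 → 23 °C; then 3 M NaOH, 30% H2O2, 0 °C
Reagents that add atoms: borane–tetrahydrofuran, [BH3-][O+]1CCCC1 (boron retained only in intermediate 18); hydrogen peroxide, OO
Why: Hydroboration–oxidation of the electron-richer trisubstituted C5=C6 alkene (the tetrasubstituted diester alkene and the tert-butyl esters should be inert to borane) by syn addition from the α face, opposite the C10 β-methyl and the β-methyl on C4, puts boron on C6 and hydrogen on C5 and so sets 5α-H (trans ring fusion) and 6α-OH.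

**Step 12**
Reactants: 19 unsaturated hydroxy diester
Product: 20 di-tert-butyl (1S,2S,4S,4aS,8aS)-4-hydroxy-5,5,8a-trimethyldecahydronaphthalene-1,2-dicarboxylate
Conditions: H2 (60 bar), Rh/Al2O3 (5 wt% Rh), EtOAc, 40 °C
Reagents that add atoms: none
Why: Heterogeneous syn hydrogenation of the tetrasubstituted maleate-type alkene from the α face, the β face being shielded by the axial C10 methyl next to C9, should deliver both hydrogens α and set C8 and C9 with both ester groups β (cis).

**Step 13**
Reactants: 20 saturated hydroxy diester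
Product: 21 di-tert-butyl (1S,2S,4aS,8aS)-5,5,8a-trimethyl-4-oxodecahydronaphthalene-1,2-dicarboxylate
Conditions: Dess–Martin periodinane, NaHCO3, CH2Cl2, 0 → 23 °C
Reagents that add atoms: none
Why: Dess–Martin oxidation of the equatorial 6α-alcohol to the C6 ketone under buffered conditions is run only after C8=C9 is saturated, so that no β,γ-unsaturated ketone able to isomerise is formed and the axial C8 ester is not epimerised.

**Step 14**
Reactants: 21 C6 ketone
Product: 22 di-tert-butyl (1S,2S,4R,4aS,8aS)-4-hydroxy-5,5,8a-trimethyldecahydronaphthalene-1,2-dicarboxylate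
Conditions: NaBH4, MeOH–THF, −20 °C; AcOH quench
Reagents that add atoms: none
Why: Borohydride reduction with hydride delivered from the α face, the β face being blocked by the syn-axial C10 methyl, the β-methyl on C4 and the 8β-ester, should give the axial 6β-alcohol, while low temperature, the acidic quench and the bulky tert-butyl ester suppress lactonisation onto C12.

**Step 15**
Reactants: 23 (2E,4E,6E)-octa-2,4,6-trienoic acid
Product: 24 (2E,4E,6E)-octa-2,4,6-trienoyl chloride
Conditions: (COCl)2 (1.2 equiv), DMF (cat.), CH2Cl2, 0 → 23 °C; used crude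
Reagents that add atoms: oxalyl chloride, ClC(=O)C(=O)Cl
Why: Acid chloride formation with oxalyl chloride under Vilsmeier-type catalysis by DMF proceeds at or below room temperature and should not isomerise the all-E triene.

**Step 16**
Reactants: 22 6β-alcohol; 24 trienoyl chloride
Product: 25 di-tert-butyl (1S,2S,4R,4aS,8aS)-4-[(2E,4E,6E)-octa-2,4,6-trienoyloxy]-5,5,8a-trimethyldecahydronaphthalene-1,2-dicarboxylate
Conditions: 24 (3 equiv), DMAP (4 equiv), CH2Cl2, 0 → 40 °C
Reagents that add atoms: (2E,4E,6E)-octa-2,4,6-trienoyl chloride (24), C/C=C/C=C/C=C/C(=O)Cl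
Why: DMAP-mediated acylation of the hindered axial alcohol through the N-acylpyridinium salt, run without a trialkylamine so that the acyl chloride is not converted to a vinylketene, retains the C6 configuration.

**Step 17**
Reactants: 25 trienoate di-tert-butyl ester
Product: 26 CNP0462207.1, (1S,2S,4R,4aS,8aS)-4-[(2E,4E,6E)-octa-2,4,6-trienoyloxy]-5,5,8a-trimethyldecahydronaphthalene-1,2-dicarboxylic acid
Conditions: CF3CO2H–CH2Cl2 (1:3), 0 → 23 °C
Reagents that add atoms: none
Why: Acidolysis of both tert-butyl esters through the tert-butyl cation (loss of 2-methylpropene) should leave the trienoate ester and the five stereocentres untouched, since no base is present that could epimerise C8 or cleave the C6 ester.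

**Compound list**

1 | β-cyclocitral (2,6,6-trimethylcyclohex-1-ene-1-carbaldehyde) | CC1=C(C=O)C(C)(C)CCC1 | starting material
2 | (−)-B-allyldiisopinocampheylborane | C=CCB([C@@H]1C[C@@H]2C[C@H]([C@H]1C)C2(C)C)[C@@H]1C[C@@H]2C[C@H]([C@H]1C)C2(C)C | starting material
3 | (S)-1-(2,6,6-trimethylcyclohex-1-en-1-yl)but-3-en-1-yl diisopinocampheylborinate | C=CC[C@H](OB([C@@H]1C[C@@H]2C[C@H]([C@H]1C)C2(C)C)[C@@H]1C[C@@H]2C[C@H]([C@H]1C)C2(C)C)C1=C(C)CCCC1(C)C | intermediate
4 | (S)-1-(2,6,6-trimethylcyclohex-1-en-1-yl)but-3-en-1-ol | C=CC[C@H](O)C1=C(C)CCCC1(C)C | intermediate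
5 | acryloyl chloride | C=CC(=O)Cl | starting material
6 | (S)-1-(2,6,6-trimethylcyclohex-1-en-1-yl)but-3-en-1-yl prop-2-enoate | C=CC[C@H](OC(=O)C=C)C1=C(C)CCCC1(C)C | intermediate
7 | (S)-6-(2,6,6-trimethylcyclohex-1-en-1-yl)-5,6-dihydro-2H-pyran-2-one | O=C1C=CC[C@H](O1)C2=C(C)CCCC2(C)C | intermediate
8 | (4R,6S)-4-(4,4,5,5-tetramethyl-1,3,2-dioxaborolan-2-yl)-6-(2,6,6-trimethylcyclohex-1-en-1-yl)oxan-2-one | O=C1C[C@H](B2OC(C)(C)C(C)(C)O2)C[C@H](O1)C3=C(C)CCCC3(C)C | intermediate
9 | (4R,6S)-4-hydroxy-6-(2,6,6-trimethylcyclohex-1-en-1-yl)oxan-2-one (4,6-trans) | O=C1C[C@H](O)C[C@H](O1)C2=C(C)CCCC2(C)C | intermediate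
10 | (2S,4R)-4,6-bis(tert-butyldimethylsilyloxy)-2-(2,6,6-trimethylcyclohex-1-en-1-yl)-3,4-dihydro-2H-pyran | CC(C)(C)[Si](C)(C)OC1=C[C@H](O[Si](C)(C)C(C)(C)C)C[C@H](O1)C2=C(C)CCCC2(C)C | intermediate
11 | tert-butyldimethylsilyl (1S,2R,8aR)-2-(tert-butyldimethylsilyloxy)-5,5,8a-trimethyl-1,2,3,5,6,7,8,8a-octahydronaphthalene-1-carboxylate | C1[C@@H](O[Si](C)(C)C(C)(C)C)[C@@H](C(=O)O[Si](C)(C)C(C)(C)C)[C@@]2(C)CCCC(C)(C)C2=C1 | intermediate
12 | (1S,2R,8aR)-2-hydroxy-5,5,8a-trimethyl-1,2,3,5,6,7,8,8a-octahydronaphthalene-1-carboxylic acid (8α-OH, 9α-CO2H, 10β-Me) | C1[C@@H](O)[C@@H](C(=O)O)[C@@]2(C)CCCC(C)(C)C2=C1 | intermediate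
13 | tert-butyl (1S,2R,8aR)-2-hydroxy-5,5,8a-trimethyl-1,2,3,5,6,7,8,8a-octahydronaphthalene-1-carboxylate | C1[C@@H](O)[C@@H](C(=O)OC(C)(C)C)[C@@]2(C)CCCC(C)(C)C2=C1 | intermediate
14 | tert-butyl (1R,8aR)-5,5,8a-trimethyl-2-oxo-1,2,3,5,6,7,8,8a-octahydronaphthalene-1-carboxylate | C1C(=O)[C@H](C(=O)OC(C)(C)C)[C@@]2(C)CCCC(C)(C)C2=C1 | intermediate
15 | tert-butyl (8aS)-5,5,8a-trimethyl-2-(trifluoromethylsulfonyloxy)-3,5,6,7,8,8a-hexahydronaphthalene-1-carboxylate | C1C(OS(=O)(=O)C(F)(F)F)=C(C(=O)OC(C)(C)C)[C@@]2(C)CCCC(C)(C)C2=C1 | intermediate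
16 | (8aS)-1-(tert-butoxycarbonyl)-5,5,8a-trimethyl-3,5,6,7,8,8a-hexahydronaphthalene-2-carboxylic acid | C1C(C(=O)O)=C(C(=O)OC(C)(C)C)[C@@]2(C)CCCC(C)(C)C2=C1 | intermediate
17 | di-tert-butyl (8aS)-5,5,8a-trimethyl-3,5,6,7,8,8a-hexahydronaphthalene-1,2-dicarboxylate | C1C(C(=O)OC(C)(C)C)=C(C(=O)OC(C)(C)C)[C@@]2(C)CCCC(C)(C)C2=C1 | intermediate
18 | di-tert-butyl (4S,4aS,8aS)-4-boranyl-5,5,8a-trimethyl-3,4,4a,5,6,7,8,8a-octahydronaphthalene-1,2-dicarboxylate | B[C@H]1CC(C(=O)OC(C)(C)C)=C(C(=O)OC(C)(C)C)[C@@]2(C)CCCC(C)(C)[C@H]12 | intermediate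
19 | di-tert-butyl (4S,4aS,8aS)-4-hydroxy-5,5,8a-trimethyl-3,4,4a,5,6,7,8,8a-octahydronaphthalene-1,2-dicarboxylate | O[C@H]1CC(C(=O)OC(C)(C)C)=C(C(=O)OC(C)(C)C)[C@@]2(C)CCCC(C)(C)[C@H]12 | intermediate
20 | di-tert-butyl (1S,2S,4S,4aS,8aS)-4-hydroxy-5,5,8a-trimethyldecahydronaphthalene-1,2-dicarboxylate | O[C@H]1C[C@H](C(=O)OC(C)(C)C)[C@H](C(=O)OC(C)(C)C)[C@@]2(C)CCCC(C)(C)[C@H]12 | intermediate
21 | di-tert-butyl (1S,2S,4aS,8aS)-5,5,8a-trimethyl-4-oxodecahydronaphthalene-1,2-dicarboxylate | O=C1C[C@H](C(=O)OC(C)(C)C)[C@H](C(=O)OC(C)(C)C)[C@@]2(C)CCCC(C)(C)[C@H]12 | intermediate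
22 | di-tert-butyl (1S,2S,4R,4aS,8aS)-4-hydroxy-5,5,8a-trimethyldecahydronaphthalene-1,2-dicarboxylate | O[C@@H]1C[C@H](C(=O)OC(C)(C)C)[C@H](C(=O)OC(C)(C)C)[C@@]2(C)CCCC(C)(C)[C@H]12 | intermediate
23 | (2E,4E,6E)-octa-2,4,6-trienoic acid | C/C=C/C=C/C=C/C(=O)O | starting material
24 | (2E,4E,6E)-octa-2,4,6-trienoyl chloride | C/C=C/C=C/C=C/C(=O)Cl | intermediate
25 | di-tert-butyl (1S,2S,4R,4aS,8aS)-4-[(2E,4E,6E)-octa-2,4,6-trienoyloxy]-5,5,8a-trimethyldecahydronaphthalene-1,2-dicarboxylate | C/C=C/C=C/C=C/C(=O)O[C@@H]1C[C@H](C(=O)OC(C)(C)C)[C@H](C(=O)OC(C)(C)C)[C@@]2(C)CCCC(C)(C)[C@H]12 | intermediate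
26 | CNP0462207.1, (1S,2S,4R,4aS,8aS)-4-[(2E,4E,6E)-octa-2,4,6-trienoyloxy]-5,5,8a-trimethyldecahydronaphthalene-1,2-dicarboxylic acid | C/C=C/C=C/C=C/C(=O)O[C@@H]1C[C@H](C(=O)O)[C@H](C(=O)O)[C@@]2(C)CCCC(C)(C)[C@H]12 | target

**Step count and risks**

Total steps: 17. Longest linear sequence: 16 (steps 1–14, 16, 17; step 15 is a one-step side branch).

Steps most likely to fail:

1. Step 5 (key step). The boat-mode rearrangement that builds a quaternary carbon at a tetrasubstituted alkene may be too slow at 110 °C. Ionisation of the allylic C6–O bond with elimination to a diene, O-to-C silyl migration in the ketene acetal, or β-elimination of silanolate before the enolate is trapped could then take over, and partial ionisation would erode the chirality transfer. Fallback, setting out from 9: Dess–Martin oxidation gives (S)-6-(2,6,6-trimethylcyclohex-1-en-1-yl)oxane-2,4-dione F1. Double enolisation with LiN(iPr)2 and trapping with Me3SiCl at −78 °C gives the bis(trimethylsilyl) dienol ether F2, in which C8 is trigonal (nothing points at the C10 methyl) and the extra donor should let the Carroll-type rearrangement run at or below room temperature, fast enough to outrun ring opening. Warming gives trimethylsilyl 2-(trimethylsilyloxy)drim-5,7-dien-11-oate F3, and cold methanolysis gives the β-keto acid F4. F4 is esterified at once with tert-butyl 2,2,2-trichloroacetimidate, and the route is rejoined at 14.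

2. Step 12. The tetrasubstituted alkene carries two tert-butyl esters and sits next to quaternary C10, so it may not adsorb and reduce at a useful rate, and forcing conditions may cause alkene migration and loss of the cis relationship. Fallback, setting out from 19: LiN(iPr)2 (3 equiv, THF, −78 °C) removes a C7 hydrogen, and kinetic protonation of the extended enolate at C9 from the α face (AcOH, −78 °C) gives the deconjugated C7=C8 isomer, di-tert-butyl (1R,4S,4aS,8aS)-4-hydroxy-5,5,8a-trimethyl-1,4,4a,5,6,7,8,8a-octahydronaphthalene-1,2-dicarboxylate F5, with the 9β-ester already in place. Its trisubstituted alkene is allylic to the 6α-hydroxyl and is hydrogenated homogeneously with [Ir(cod)(PCy3)(py)]PF6 and H2 in CH2Cl2, the hydroxyl directing hydrogen to the α face of C8. This returns to the route at 20.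

3. Step 16. Acylation of the axial 6β-hydroxyl, flanked by three syn-axial groups, may be slower than vinylketene formation from the acyl chloride (deconjugation, oligomerisation) or than lactonisation of the hydroxyl onto the C12 ester. Fallback, setting out from 22: esterification with diethylphosphonoacetic acid and DCC, which acylates through a small and very electrophilic phosphonoketene, gives the 6β-(diethylphosphonoacetate) F6. A Horner–Wadsworth–Emmons reaction of F6 with (2E,4E)-hexa-2,4-dienal under LiCl and iPr2NEt in MeCN then builds the all-E trienoate on the ester already in place and returns to the route at 25.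

**Further compounds**

F1 | step 5 | (S)-6-(2,6,6-trimethylcyclohex-1-en-1-yl)oxane-2,4-dione | O=C1CC(=O)C[C@H](O1)C2=C(C)CCCC2(C)C
F2 | step 5 | (2S)-2-(2,6,6-trimethylcyclohex-1-en-1-yl)-4,6-bis(trimethylsilyloxy)-2H-pyran | C[Si](C)(C)OC1=CC(O[Si](C)(C)C)=C[C@H](O1)C2=C(C)CCCC2(C)C
F3 | step 5 | trimethylsilyl (1S,8aR)-5,5,8a-trimethyl-2-(trimethylsilyloxy)-1,5,6,7,8,8a-hexahydronaphthalene-1-carboxylate | C1=C(O[Si](C)(C)C)[C@@H](C(=O)O[Si](C)(C)C)[C@@]2(C)CCCC(C)(C)C2=C1
F4 | step 5 | (1S,8aR)-5,5,8a-trimethyl-2-oxo-1,2,3,5,6,7,8,8a-octahydronaphthalene-1-carboxylic acid | C1C(=O)[C@@H](C(=O)O)[C@@]2(C)CCCC(C)(C)C2=C1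
F5 | step 12 | di-tert-butyl (1R,4S,4aS,8aS)-4-hydroxy-5,5,8a-trimethyl-1,4,4a,5,6,7,8,8a-octahydronaphthalene-1,2-dicarboxylate | O[C@H]1C=C(C(=O)OC(C)(C)C)[C@H](C(=O)OC(C)(C)C)[C@@]2(C)CCCC(C)(C)[C@H]12
F6 | step 16 | di-tert-butyl (1S,2S,4R,4aS,8aS)-4-[2-(diethoxyphosphoryl)acetoxy]-5,5,8a-trimethyldecahydronaphthalene-1,2-dicarboxylate | CCOP(=O)(OCC)CC(=O)O[C@@H]1C[C@H](C(=O)OC(C)(C)C)[C@H](C(=O)OC(C)(C)C)[C@@]2(C)CCCC(C)(C)[C@H]12
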